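The lactone is disconnected across O1–C5 and C4–Br: in the furanone ring the ring oxygen and the vinylic bromine sit on the neighbouring carbons C5 and C4, the pattern left when a carboxyl group and bromine add across the distal double bond of a 2,3-allenoic acid. One CuBr2 bromolactonisation thus closes the ring and installs the C4 bromide. Its precursor is 2-[(1R)-1-silyloxybutyl]penta-2,3-dienoic acid, with C1' set by asymmetric transfer hydrogenation and protected as an acid-stable TBDPS ether. Afterwards C5 and its methyl group (C6) are taken to the dibromomethylene unit by enol-ether bromination and two bromine addition–elimination rounds, and desilylation gives the target.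

Key step: step 7

Remark: lactone numbering is O1, C2(=O), C3, C4(Br), C5, exocyclic C6, carbinol carbon C1'. Only C1' is carried with defined configuration (R); the carbonate carbinol, the allene axis and C5 are handled as epimer mixtures because all three are erased before the end.

Step 1
Reactants: 1 bis(trimethylsilyl)acetylene; 2 butanoyl chloride
Product: 3 1-(trimethylsilyl)hex-1-yn-3-one
Conditions: AlCl3, CH2Cl2, 0 °C
Reagents that add atoms: none
Why: Friedel–Crafts-type acylative ipso-desilylation of an alkynylsilane, in which the acylium–AlCl3 complex attacks a silyl-bearing alkyne carbon and chloride removes that SiMe3 group, while the electron-poor ynone formed should not react a second time.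

Step 2
Reactants: 3 1-(trimethylsilyl)hex-1-yn-3-one
Product: 4 (3R)-1-(trimethylsilyl)hex-1-yn-3-ol
Conditions: Ru[(R,R)-TsDPEN](p-cymene) (1 mol%, preformed from RuCl[(R,R)-TsDPEN](p-cymene) and KOH), i-PrOH, rt
Reagents that add atoms: none
Why: Noyori asymmetric transfer hydrogenation of an alkynyl ketone, in which the Ru–H/N–H pair transfers hydride and proton through a six-membered transition state with the alkynyl group in the place an aryl group takes with aryl ketones, so the (R,R)-catalyst should set the carbinol (the future C1') as R under catalyst control without touching the triple bond.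

Step 3
Reactants: 4 (3R)-1-(trimethylsilyl)hex-1-yn-3-ol
Product: 6 tert-butyl{[(3R)-hex-1-yn-3-yl]oxy}diphenylsilane, via bis-silyl alkyne 5 (not isolated)
Conditions: TBDPSCl, imidazole, DMF, rt; then MeOH, K2CO3 (0.2 equiv), rt
Reagents that add atoms: tert-butyl(chloro)diphenylsilane, CC(C)(C)[Si](Cl)(c1ccccc1)c1ccccc1
Why: Imidazole-promoted O-silylation of a secondary alcohol followed in the same flask by methanolysis of the alkynyl C–Si bond, which is selective because the hindered TBDPS ether resists methoxide, and the stereocentre is not involved.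

Step 4
Reactants: 6 tert-butyl{[(3R)-hex-1-yn-3-yl]oxy}diphenylsilane; 7 acetaldehyde
Product: 10 methyl (5R)-5-(tert-butyldiphenylsilyloxy)oct-3-yn-2-yl carbonate (both C2 epimers), via lithium acetylide 8 (not isolated), via lithium alkoxide 9 (not isolated)
Conditions: n-BuLi, THF, −78 °C; MeCHO, −78 °C; then ClCO2Me, −78 °C to rt
Reagents that add atoms: methyl chloroformate, COC(=O)Cl
Why: Acetylide addition to an aldehyde with in situ O-acylation of the lithium alkoxide by the chloroformate; the new carbinol centre is uncontrolled and need not be controlled, since it becomes the allene terminus and later the trigonal C5.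

Step 5
Reactants: 10 methyl (5R)-5-(tert-butyldiphenylsilyloxy)oct-3-yn-2-yl carbonate; 11 carbon monoxide
Product: 12 methyl 2-[(1R)-1-(tert-butyldiphenylsilyloxy)butyl]penta-2,3-dienoate (both allene epimers)
Conditions: Pd(OAc)2 (5 mol%), PPh3 (20 mol%), CO (10 bar), MeOH, 40 °C
Reagents that add atoms: methanol, CO
Why: Tsuji carbonylation of a propargylic carbonate, in which zerovalent palladium formed in situ displaces the carbonate in SN2′ fashion to an allenylpalladium methoxide with loss of CO2, and CO insertion then methanolysis should give the 2,3-dienoate with the ester on the carbon that carries C1'; the allene axis forms as a mixture, which is irrelevant.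

Step 6
Reactants: 12 methyl 2-[(1R)-1-(tert-butyldiphenylsilyloxy)butyl]penta-2,3-dienoate
Product: 14 2-[(1R)-1-(tert-butyldiphenylsilyloxy)butyl]penta-2,3-dienoic acid (both allene epimers), via lithium carboxylate 13 (not isolated)
Conditions: LiOH·H2O, THF/MeOH/H2O, rt; then 1 M HCl, 0 °C
Reagents that add atoms: lithium hydroxide, [Li+].[OH-]
Why: Ester saponification (BAc2) at room temperature, safe because C2 carries no hydrogen through which the allene could isomerise and the TBDPS ether is stable to LiOH.

Step 7
Reactants: 14 2-[(1R)-1-(tert-butyldiphenylsilyloxy)butyl]penta-2,3-dienoic acid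
Product: 15 4-bromo-3-[(1R)-1-(tert-butyldiphenylsilyloxy)butyl]-5-methylfuran-2(5H)-one (both C5 epimers)
Conditions: CuBr2 (4 equiv), acetone/H2O (2:1), 65 °C
Reagents that add atoms: copper dibromide, Br[Cu]Br
Why: Divalent copper coordinates the distal double bond of the allenoic acid (acid C3=C4) and the carboxyl oxygen adds to the terminus, giving a lactone with a carbon–copper bond at the former central carbon; a second CuBr2 turns that bond into C4–Br, so two CuBr2 end as two CuBr and HBr. The closest known reaction type is the CuX2-mediated halolactonisation of 2,3-allenoic acids to 4-halofuran-2(5H)-ones. The furanone ring closes in a 5-endo-trig mode onto the trigonal allene terminus, which becomes C5. The one new stereocentre, C5, is formed without control, which is acceptable because it becomes trigonal in step 8; C1' is a spectator. The step needs regioselectivity (oxygen to the terminus, bromine to the central carbon) and chemoselectivity for the carboxyl nucleophile: the first follows from the 2,3-relationship of carboxyl and allene, since attack at the central carbon would give a four-membered ring, and the second from masking the C1' oxygen as a TBDPS ether, which should withstand the hot aqueous HBr/CuBr2 medium that would strip a TBS ether and free a competing hydroxyl.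

Step 8
Reactants: 15 4-bromo-3-[(1R)-1-(tert-butyldiphenylsilyloxy)butyl]-5-methylfuran-2(5H)-one
Product: 18 4-bromo-3-[(1R)-1-(tert-butyldiphenylsilyloxy)butyl]-5-methylidenefuran-2(5H)-one, via silyloxyfuran 16 (not isolated), via C5 bromide 17 (not isolated)
Conditions: TBSOTf, Et3N, CH2Cl2, 0 °C; NBS, −78 °C; then Et3N, 0 °C to rt
Reagents that add atoms: none
Why: Soft enolisation turns the butenolide, whose only acidic hydrogen is at C5, into the aromatic 2-silyloxyfuran, NBS brominates this silyl dienol ether at C5 (γ-halogenation of a silyloxyfuran), and Et3N effects E2 loss of HBr toward the methyl group, the only site with β-hydrogens, so the uncontrolled C5 centre is erased and the non-radical conditions leave the C1'–H alone.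

Step 9
Reactants: 18 4-bromo-3-[(1R)-1-(tert-butyldiphenylsilyloxy)butyl]-5-methylidenefuran-2(5H)-one
Product: 20 (5Z)-4-bromo-5-(bromomethylidene)-3-[(1R)-1-(tert-butyldiphenylsilyloxy)butyl]furan-2(5H)-one, via bromine adduct 19 (not isolated)
Conditions: Br2 (1.1 equiv), CH2Cl2, 0 °C, dark; then DBU, 0 °C
Reagents that add atoms: bromine, BrBr
Why: Electrophilic bromine addition to the exocyclic enol-ester double bond followed by DBU dehydrobromination (the bromination–dehydrobromination sequence used on 4-bromo-5-methylene butenolides), in which the labile tertiary C5 bromide leaves with the only available β-hydrogen on C6; the Z isomer should dominate, but the geometry disappears in step 10.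

Step 10
Reactants: 20 (5Z)-4-bromo-5-(bromomethylidene)-3-[(1R)-1-(tert-butyldiphenylsilyloxy)butyl]furan-2(5H)-one
Product: 22 4-bromo-5-(dibromomethylidene)-3-[(1R)-1-(tert-butyldiphenylsilyloxy)butyl]furan-2(5H)-one, via bromine adduct 21 (not isolated)
Conditions: Br2 (3 equiv), CH2Cl2, rt, dark; evaporate; then DBU, CH2Cl2, 0 °C
Reagents that add atoms: bromine, BrBr
Why: A second bromine addition–dehydrobromination on the same C5=C6 bond, run with excess Br2 in the dark to keep the less nucleophilic bromoalkene on the ionic pathway, after which DBU removes the acidic CHBr2 hydrogen with loss of the C5 bromide to give a dibromomethylene group that has no geometry to control.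

Step 11
Reactants: 22 4-bromo-5-(dibromomethylidene)-3-[(1R)-1-(tert-butyldiphenylsilyloxy)butyl]furan-2(5H)-one
Product: 23 4-bromo-5-(dibromomethylidene)-3-[(1R)-1-hydroxybutyl]furan-2(5H)-one
Conditions: HF·pyridine, THF, 0 °C to rt
Reagents that add atoms: none
Why: Fluoride-driven Si–O cleavage under acidic conditions, chosen because 5-ylidene bromobutenolides tolerate acid but not basic fluoride or nucleophiles, and since the C1'–O bond is never broken the R configuration set in step 2 is retained.

Compound list
1 | bis(trimethylsilyl)acetylene | C[Si](C)(C)C#C[Si](C)(C)C | starting material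
2 | butanoyl chloride | CCCC(=O)Cl | starting material
3 | 1-(trimethylsilyl)hex-1-yn-3-one | CCCC(=O)C#C[Si](C)(C)C | intermediate
4 | (3R)-1-(trimethylsilyl)hex-1-yn-3-ol | CCC[C@@H](O)C#C[Si](C)(C)C | intermediate
5 | tert-butyldiphenyl{[(3R)-1-(trimethylsilyl)hex-1-yn-3-yl]oxy}silane | CCC[C@@H](O[Si](c1ccccc1)(c1ccccc1)C(C)(C)C)C#C[Si](C)(C)C | intermediate
6 | tert-butyl{[(3R)-hex-1-yn-3-yl]oxy}diphenylsilane | CCC[C@@H](O[Si](c1ccccc1)(c1ccccc1)C(C)(C)C)C#C | intermediate
7 | acetaldehyde | CC=O | starting material
8 | lithium acetylide of 6 | CCC[C@@H](O[Si](c1ccccc1)(c1ccccc1)C(C)(C)C)C#C[Li] | intermediate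
9 | lithium (5R)-5-(tert-butyldiphenylsilyloxy)oct-3-yn-2-olate (both C2 epimers) | CCC[C@@H](O[Si](c1ccccc1)(c1ccccc1)C(C)(C)C)C#CC(C)O[Li] | intermediate
10 | methyl (5R)-5-(tert-butyldiphenylsilyloxy)oct-3-yn-2-yl carbonate (both C2 epimers) | CCC[C@@H](O[Si](c1ccccc1)(c1ccccc1)C(C)(C)C)C#CC(C)OC(=O)OC | intermediate
11 | carbon monoxide | [C-]#[O+] | starting material
12 | methyl 2-[(1R)-1-(tert-butyldiphenylsilyloxy)butyl]penta-2,3-dienoate (both allene epimers) | CCC[C@@H](O[Si](c1ccccc1)(c1ccccc1)C(C)(C)C)C(=C=CC)C(=O)OC | intermediate
13 | lithium 2-[(1R)-1-(tert-butyldiphenylsilyloxy)butyl]penta-2,3-dienoate | CCC[C@@H](O[Si](c1ccccc1)(c1ccccc1)C(C)(C)C)C(=C=CC)C(=O)[O-].[Li+] | intermediate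
14 | 2-[(1R)-1-(tert-butyldiphenylsilyloxy)butyl]penta-2,3-dienoic acid (both allene epimers) | CCC[C@@H](O[Si](c1ccccc1)(c1ccccc1)C(C)(C)C)C(=C=CC)C(=O)O | intermediate
15 | 4-bromo-3-[(1R)-1-(tert-butyldiphenylsilyloxy)butyl]-5-methylfuran-2(5H)-one (both C5 epimers) | CCC[C@@H](O[Si](c1ccccc1)(c1ccccc1)C(C)(C)C)C1=C(Br)C(C)OC1=O | intermediate
16 | {[4-bromo-3-[(1R)-1-(tert-butyldiphenylsilyloxy)butyl]-5-methylfuran-2-yl]oxy}(tert-butyl)dimethylsilane | CCC[C@@H](O[Si](c1ccccc1)(c1ccccc1)C(C)(C)C)c1c(Br)c(C)oc1O[Si](C)(C)C(C)(C)C | intermediate
17 | 4,5-dibromo-3-[(1R)-1-(tert-butyldiphenylsilyloxy)butyl]-5-methylfuran-2(5H)-one (both C5 epimers) | CCC[C@@H](O[Si](c1ccccc1)(c1ccccc1)C(C)(C)C)C1=C(Br)C(C)(Br)OC1=O | intermediate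
18 | 4-bromo-3-[(1R)-1-(tert-butyldiphenylsilyloxy)butyl]-5-methylidenefuran-2(5H)-one | CCC[C@@H](O[Si](c1ccccc1)(c1ccccc1)C(C)(C)C)C1=C(Br)C(=C)OC1=O | intermediate
19 | 4,5-dibromo-5-(bromomethyl)-3-[(1R)-1-(tert-butyldiphenylsilyloxy)butyl]furan-2(5H)-one (both C5 epimers) | CCC[C@@H](O[Si](c1ccccc1)(c1ccccc1)C(C)(C)C)C1=C(Br)C(Br)(CBr)OC1=O | intermediate
20 | (5Z)-4-bromo-5-(bromomethylidene)-3-[(1R)-1-(tert-butyldiphenylsilyloxy)butyl]furan-2(5H)-one | CCC[C@@H](O[Si](c1ccccc1)(c1ccccc1)C(C)(C)C)C1=C(Br)/C(=C/Br)OC1=O | intermediate
21 | 4,5-dibromo-5-(dibromomethyl)-3-[(1R)-1-(tert-butyldiphenylsilyloxy)butyl]furan-2(5H)-one (both C5 epimers) | CCC[C@@H](O[Si](c1ccccc1)(c1ccccc1)C(C)(C)C)C1=C(Br)C(Br)(C(Br)Br)OC1=O | intermediate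
22 | 4-bromo-5-(dibromomethylidene)-3-[(1R)-1-(tert-butyldiphenylsilyloxy)butyl]furan-2(5H)-one | CCC[C@@H](O[Si](c1ccccc1)(c1ccccc1)C(C)(C)C)C1=C(Br)C(=C(Br)Br)OC1=O | intermediate
23 | 4-bromo-5-(dibromomethylidene)-3-[(1R)-1-hydroxybutyl]furan-2(5H)-one | CCC[C@@H](O)C1=C(Br)C(=C(Br)Br)OC1=O | target

Total step count: 11. Longest linear sequence: 11 steps (from 1 and 2 to 23; the route is fully linear).

Steps most likely to fail

Step 7 (key step). The HBr released at 65 °C could still erode the silyl ether, and the freed C1' hydroxyl would then compete with the carboxyl group for the copper-activated allene, or the allenoic acid could be consumed by hydration. The fallback sets out from acid 14 and comes back at lactone 15. It replaces copper oxymetalation by a metal-free, base-buffered bromiranium cyclisation (NBS, K2CO3, MeCN/H2O, 0 °C to rt): the carboxylate opens the bromiranium ion of the distal double bond at the terminus, which forms the same O1–C5 and C4–Br bonds in a medium that cannot desilylate. No compound outside the list arises (F0).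

Step 8. In the one-flask sequence the bromination may not stop at C5: NBS could attack the exocyclic enol-ester alkene as it forms, or the tertiary bromide could ionise and scramble. The fallback sets out from 15 and comes back at 18. It uses an oxygen electrophile that stops at a stable lactol: silyloxyfuran 16 is prepared as before and isolated, then oxidised with dimethyldioxirane (acetone, −78 °C) to 4-bromo-3-[(1R)-1-(tert-butyldiphenylsilyloxy)butyl]-5-hydroxy-5-methylfuran-2(5H)-one F1. This is dehydrated with P2O5 in toluene, a dehydration known for 4-bromo-5-hydroxy-5-methyl butenolides, to give 18.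

Step 10. Ionic addition of bromine to the deactivated bromoalkene may be too slow, and forcing it with light or heat opens a radical pathway that abstracts the C1' hydrogen and oxidises the silyl ether carbon. The fallback sets out from 18 and comes back at 22, bypassing steps 9 and 10. Ozonolysis of the exocyclic methylene (O3, CH2Cl2, −78 °C; then Me2S) gives 3-bromo-4-[(1R)-1-(tert-butyldiphenylsilyloxy)butyl]furan-2,5-dione F2. Ramirez-type dibromomethylenation (CBr4, PPh3, CH2Cl2, 0 °C to rt) should then occur at the less hindered anhydride carbonyl, the one next to the bromine-bearing carbon and remote from the bulky silyloxybutyl group, to give 22.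

Further compounds
F0 | step 7 | none | none
F1 | step 8 | 4-bromo-3-[(1R)-1-(tert-butyldiphenylsilyloxy)butyl]-5-hydroxy-5-methylfuran-2(5H)-one | CCC[C@@H](O[Si](c1ccccc1)(c1ccccc1)C(C)(C)C)C1=C(Br)C(C)(O)OC1=O
F2 | step 10 | 3-bromo-4-[(1R)-1-(tert-butyldiphenylsilyloxy)butyl]furan-2,5-dione | CCC[C@@H](O[Si](c1ccccc1)(c1ccccc1)C(C)(C)C)C1=C(Br)C(=O)OC1=O
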